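**Plan**

- Retrosynthesis: the C3–O and C6–O bonds are cut together, C3 by way of its ketone. These two oxygens stand 1,4 across the C1=C2 double bond of the cyclohexene ring, which is the retron for adding dioxygen to a C6=C1–C2=C3 diene that already carries the trans O4/O5 pair. The diene goes back to shikimic acid by returning the C3 oxygen and removing the O-protecting groups.
- Forward: no carbocycle is built; the six-membered ring is that of shikimic acid. C7 is reduced, O5 and O7 are benzoylated, O3 is oxidised so that O4 alone can be silylated, and C3 is reduced and dehydrated 1,4 to the diene. Dioxygen is then added across C3/C6 and the transient peroxide ring is opened in the same flask; reduction at C3 and desilylation finish the synthesis.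
- Stereochemistry: C4 and C5 are those of shikimic acid. C6 comes from the face of the cycloaddition, anti to the O4 silyl ether. C3 comes from equatorial delivery of a bulky hydride, cis to O4.

Key step: step 9

Remark on notation: C1 is the ring carbon bearing the exocyclic carbon C7, C2 is its vinylic neighbour, and C3, C4, C5, C6 follow round the ring (ring benzoate on C5); β is the ring face carrying O3 and O4 of shikimic acid, α the face carrying O5.

**Route**

Step 1
Reactants: 1 shikimic acid
Product: 3 methyl 3,4-O-isopropylideneshikimate (3β,4β-acetonide; free 5α-hydroxyl), via methyl shikimate 2 (not isolated)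
Conditions: MeOH, camphorsulfonic acid (cat.), reflux; evaporate; Me2C(OMe)2, acetone, rt
Reagents that add atoms: methanol, CO; 2,2-dimethoxypropane, COC(C)(C)OC
Why: Fischer esterification is followed by acid-catalysed acetal exchange, which bridges only the cis-disposed O3 and O4 because the trans O4/O5 pair cannot close an unstrained dioxolane, so O5 is left as the single free hydroxyl.

Step 2
Reactants: 3 methyl 3,4-O-isopropylideneshikimate
Product: 4 (5α-hydroxy-3β,4β-isopropylidenedioxycyclohex-1-en-1-yl)methanol
Conditions: i-Bu2AlH (4 equiv), CH2Cl2, −78 → 0 °C; aq. potassium sodium tartrate (KNaC4H4O6)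
Reagents that add atoms: none
Why: i-Bu2AlH reduces the conjugated ester 1,2 to the primary allylic alcohol at C7, a standard ester-to-alcohol hydride reduction that leaves the acetonide, the alkene and all three stereocentres untouched.

Step 3
Reactants: 4 (5α-hydroxy-3β,4β-isopropylidenedioxycyclohex-1-en-1-yl)methanol; 5 benzoyl chloride
Product: 6 (5α-benzoyloxy-3β,4β-isopropylidenedioxycyclohex-1-en-1-yl)methyl benzoate
Conditions: BzCl (2.5 equiv), pyridine, DMAP (cat.), CH2Cl2, 0 °C → rt
Reagents that add atoms: benzoyl chloride, O=C(Cl)c1ccccc1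
Why: DMAP-catalysed acylation of both free hydroxyls places the two benzoates of the target on O5 and O7 while O3 and O4 are still masked together.

Step 4
Reactants: 6 acetonide dibenzoate
Product: 7 (5α-benzoyloxy-3β,4β-dihydroxycyclohex-1-en-1-yl)methyl benzoate
Conditions: AcOH/H2O (4:1), 45 °C
Reagents that add atoms: none
Why: Acid-catalysed acetal hydrolysis frees the cis-diol under conditions that benzoates tolerate and that are too weakly acidic to ionise the allylic C3–O bond.

Step 5
Reactants: 7 diol dibenzoate
Product: 8 (5α-benzoyloxy-4β-hydroxy-3-oxocyclohex-1-en-1-yl)methyl benzoate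
Conditions: MnO2 (activated, excess), CH2Cl2, rt
Reagents that add atoms: none
Why: MnO2 oxidises allylic alcohols selectively, so only O3 becomes the enone carbonyl and O4 remains as the one free hydroxyl, which settles the O3/O4 regiochemistry of the silylation that follows.

Step 6
Reactants: 8 4β-hydroxy enone; 9 tert-butyldimethylsilyl trifluoromethanesulfonate
Product: 10 [5α-benzoyloxy-4β-(tert-butyldimethylsilyloxy)-3-oxocyclohex-1-en-1-yl]methyl benzoate
Conditions: TBSOTf (1.2 equiv), 2,6-lutidine, CH2Cl2, −78 °C
Reagents that add atoms: tert-butyldimethylsilyl trifluoromethanesulfonate, CC(C)(C)[Si](C)(C)OS(=O)(=O)C(F)(F)F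
Why: O-silylation by the silyl triflate with a hindered pyridine is fast at −78 °C, where the base is too weak to enolise the ketone or to expel the β-benzoate.

Step 7
Reactants: 10 silyloxy enone
Product: 11 [5α-benzoyloxy-4β-(tert-butyldimethylsilyloxy)-3β-hydroxycyclohex-1-en-1-yl]methyl benzoate
Conditions: LiBH(s-Bu)3 (L-Selectride, 1.2 equiv), THF, −78 °C; AcOH
Reagents that add atoms: none
Why: The bulky trialkylborohydride reduces this β-substituted enone 1,2 and, as with 2-alkoxycyclohexanones, enters along the equatorial direction on the α face (clear of the axial H5 on the β face), which should give the pseudoaxial 3β alcohol cis to the silyl ether, the geometry the sigmatropic shift of step 8 needs, although the 3α epimer would converge on the same diene.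

Step 8
Reactants: 11 3β allylic alcohol
Product: 14 [5α-benzoyloxy-4β-(tert-butyldimethylsilyloxy)cyclohexa-1(6),2-dien-1-yl]methyl benzoate, via allylic sulfenate 12 (not isolated), via allylic sulfoxide 13 (not isolated)
Conditions: 2,4-(O2N)2C6H3SCl, Et3N, ClCH2CH2Cl, 0 °C → 50 °C
Reagents that add atoms: none
Why: The known 1,4-dehydration of allylic alcohols through their 2,4-dinitrobenzenesulfenates is used: the sulfenate undergoes the [2,3]-sigmatropic shift (the Mislow–Evans rearrangement run toward the sulfoxide) to the tertiary C1 sulfoxide on the β face, whose thermal syn-elimination takes the cis H6 and not a hydrogen of the oxygen-bearing C7, giving the C6=C1–C2=C3 diene with C4 and C5 untouched.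

Step 9
Reactants: 14 diene (4β-silyloxy, 5α-benzoyloxy, C7 benzoate)
Product: 16 [5α-benzoyloxy-4β-(tert-butyldimethylsilyloxy)-6α-hydroxy-3-oxocyclohex-1-en-1-yl]methyl benzoate, via endoperoxide 15 (not isolated)
Conditions: O2, tetraphenylporphyrin (cat.), CH2Cl2, visible light, −78 °C; then N2 purge, Et3N (0.5 equiv), −40 → 0 °C
Reagents that add atoms: dioxygen, O=O
Why: Sensitised singlet oxygen adds suprafacially across C3 and C6 of the s-cis diene in a [4+2] cycloaddition, the standard photooxygenation of cyclohexa-1,3-dienes, and Et3N then isomerises the bicyclic peroxide by Kornblum–DeLaMare rearrangement, removing H3 as the O–O bond breaks. The only ring closed is the peroxide bridge of the 2,3-dioxabicyclo[2.2.2]oct-5-ene 15, formed in the concerted cycloaddition and opened again in the same flask, so no ring lasts. The one stereocentre that survives, C6, is set by the face of attack: oxygen should come anti to the pseudoaxial, electron-rich 4β silyl ether, and since both C–O bonds form on one face the C6 oxygen arrives on the α face, cis to the C5 benzoate. The C3–O centre formed alongside has the wrong sense and is erased as the ketone, to be reset in step 10. Two selectivities are needed, α-face attack and loss of H3 rather than H6; the first rests on the bulk and lone-pair repulsion of the silyloxy group compared with the flatter, less basic benzoate, the second on H3 standing beside the unsubstituted vinylic C2 while H6 is crowded by the fully substituted C1 and its CH2OBz arm. Sub-stoichiometric amine at low temperature limits loss of benzoic acid from the β-benzoyloxy ketone and benzoyl shift to O6.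

Step 10
Reactants: 16 6α-hydroxy enone
Product: 17 [5α-benzoyloxy-4β-(tert-butyldimethylsilyloxy)-3β,6α-dihydroxycyclohex-1-en-1-yl]methyl benzoate
Conditions: LiBH(s-Bu)3 (L-Selectride, 2.5 equiv), THF, −78 °C; AcOH at −78 °C
Reagents that add atoms: none
Why: As in step 7, the bulky hydride adds 1,2 to the enone, whose β-carbon C1 is fully substituted, along the equatorial direction on the α face, opposite the axial H5 and clear of the 4β silyl ether, which sets the new C3 stereocentre as the 3β alcohol cis to O4, while the low temperature and acidic quench keep the C6 alkoxide from taking the neighbouring benzoyl group.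

Step 11
Reactants: 17 silyl ether diol
Product: 18 [(3R,4R,5R,6R)-5-benzoyloxy-3,4,6-trihydroxycyclohex-1-en-1-yl]methyl benzoate (CNP0198957.3)
Conditions: HF·pyridine, pyridine, THF, 0 °C → rt
Reagents that add atoms: none
Why: Fluoride cleavage of the silyl ether under buffered, weakly acidic conditions frees O4 without benzoyl migration to the neighbouring hydroxyls and touches no stereocentre.

**Compound list**

1 | shikimic acid, (3R,4S,5R)-3,4,5-trihydroxycyclohex-1-ene-1-carboxylic acid | OC(=O)C1=C[C@@H](O)[C@@H](O)[C@H](O)C1 | starting material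
2 | methyl shikimate | COC(=O)C1=C[C@@H](O)[C@@H](O)[C@H](O)C1 | intermediate
3 | methyl 3,4-O-isopropylideneshikimate (3β,4β-acetonide, 5α-OH) | COC(=O)C1=C[C@H]2OC(C)(C)O[C@H]2[C@H](O)C1 | intermediate
4 | (5α-hydroxy-3β,4β-isopropylidenedioxycyclohex-1-en-1-yl)methanol | OCC1=C[C@H]2OC(C)(C)O[C@H]2[C@H](O)C1 | intermediate
5 | benzoyl chloride | O=C(Cl)c1ccccc1 | starting material
6 | (5α-benzoyloxy-3β,4β-isopropylidenedioxycyclohex-1-en-1-yl)methyl benzoate | O=C(OCC1=C[C@H]2OC(C)(C)O[C@H]2[C@H](OC(=O)c2ccccc2)C1)c1ccccc1 | intermediate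
7 | (5α-benzoyloxy-3β,4β-dihydroxycyclohex-1-en-1-yl)methyl benzoate | O=C(OCC1=C[C@@H](O)[C@@H](O)[C@H](OC(=O)c2ccccc2)C1)c1ccccc1 | intermediate
8 | (5α-benzoyloxy-4β-hydroxy-3-oxocyclohex-1-en-1-yl)methyl benzoate | O=C(OCC1=CC(=O)[C@@H](O)[C@H](OC(=O)c2ccccc2)C1)c1ccccc1 | intermediate
9 | tert-butyldimethylsilyl trifluoromethanesulfonate | CC(C)(C)[Si](C)(C)OS(=O)(=O)C(F)(F)F | starting material
10 | [5α-benzoyloxy-4β-(tert-butyldimethylsilyloxy)-3-oxocyclohex-1-en-1-yl]methyl benzoate | O=C(OCC1=CC(=O)[C@@H](O[Si](C)(C)C(C)(C)C)[C@H](OC(=O)c2ccccc2)C1)c1ccccc1 | intermediate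
11 | [5α-benzoyloxy-4β-(tert-butyldimethylsilyloxy)-3β-hydroxycyclohex-1-en-1-yl]methyl benzoate | O=C(OCC1=C[C@@H](O)[C@@H](O[Si](C)(C)C(C)(C)C)[C@H](OC(=O)c2ccccc2)C1)c1ccccc1 | intermediate
12 | allylic sulfenate: 3β-O-(2,4-dinitrophenylsulfanyl) derivative of 11 | O=C(OCC1=C[C@@H](OSc2ccc(cc2[N+](=O)[O-])[N+](=O)[O-])[C@@H](O[Si](C)(C)C(C)(C)C)[C@H](OC(=O)c2ccccc2)C1)c1ccccc1 | intermediate
13 | allylic sulfoxide: [5α-benzoyloxy-4β-(tert-butyldimethylsilyloxy)-1β-(2,4-dinitrophenylsulfinyl)cyclohex-2-en-1-yl]methyl benzoate, sulfur configuration not defined | O=C(OC[C@]1(S(=O)c2ccc(cc2[N+](=O)[O-])[N+](=O)[O-])C=C[C@@H](O[Si](C)(C)C(C)(C)C)[C@H](OC(=O)c2ccccc2)C1)c1ccccc1 | intermediate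
14 | diene: [(4R,5R)-5-benzoyloxy-4-(tert-butyldimethylsilyloxy)cyclohexa-1(6),2-dien-1-yl]methyl benzoate (4β-OSi, 5α-OBz) | O=C(OCC1=C[C@@H](OC(=O)c2ccccc2)[C@H](O[Si](C)(C)C(C)(C)C)C=C1)c1ccccc1 | intermediate
15 | endoperoxide: 14 bridged from C3 to C6 by O–O on the α face (2,3-dioxabicyclo[2.2.2]oct-5-ene, alkene C1=C2, 4β-OSi, 5α-OBz) | O=C(OCC1=C[C@@H]2OO[C@H]1[C@@H](OC(=O)c3ccccc3)[C@@H]2O[Si](C)(C)C(C)(C)C)c1ccccc1 | intermediate
16 | [(4S,5R,6R)-5-benzoyloxy-4-(tert-butyldimethylsilyloxy)-6-hydroxy-3-oxocyclohex-1-en-1-yl]methyl benzoate (4β-OSi, 5α-OBz, 6α-OH) | O=C(OCC1=CC(=O)[C@@H](O[Si](C)(C)C(C)(C)C)[C@H](OC(=O)c2ccccc2)[C@@H]1O)c1ccccc1 | intermediate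
17 | [5α-benzoyloxy-4β-(tert-butyldimethylsilyloxy)-3β,6α-dihydroxycyclohex-1-en-1-yl]methyl benzoate | O=C(OCC1=C[C@@H](O)[C@@H](O[Si](C)(C)C(C)(C)C)[C@H](OC(=O)c2ccccc2)[C@@H]1O)c1ccccc1 | intermediate
18 | [(3R,4R,5R,6R)-5-benzoyloxy-3,4,6-trihydroxycyclohex-1-en-1-yl]methyl benzoate (3β,4β,6α-triol, 5α-benzoate) | O=C(OCC1=C[C@@H](O)[C@@H](O)[C@H](OC(=O)c2ccccc2)[C@@H]1O)c1ccccc1 | target

**Step count and risks**

Total step count: 11. Longest linear sequence: 11 steps (1 to 18; the route is fully linear).

Steps most likely to fail: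

1. Step 9. Facial control in the cycloaddition may be lost, with oxygen approaching syn to the silyl ether because the C5 benzoate beside the more nucleophilic diene terminus steers it to the β face. Removal of H6 instead of H3, or amine-induced loss of benzoic acid from the product, would add to the damage. The fallback sets out from 6 and rejoins at 18, and it introduces the C6 oxygen by allylic C–H oxidation instead of cycloaddition. Riley oxidation of acetonide dibenzoate 6 (SeO2 cat., t-BuOOH, CH2Cl2, or SeO2 in dioxane at 80 °C) should begin with an ene reaction in which selenium bonds to C2 on the α face, away from the β-fused acetonide, and abstracts the pseudoaxial H6α. The [2,3] shift that follows places the hydroxyl on C6 on that same face, the ring methylene being preferred over the oxygen-bearing C7, to give the 6α-hydroxy acetonide F1. Aqueous acetic acid (45 °C) then cleaves the acetonide of F1 and gives 18 directly.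

2. Step 10. Hydride may be delivered along the axial direction on the β face, giving the 3α epimer, or the C5 benzoyl group may shift to the C6 alkoxide. The fallback sets out from 16 and rejoins at 18, and it sets C3 by inversion instead of by direct reduction. The C6 hydroxyl of 16 is capped with Et3SiOTf and 2,6-lutidine (CH2Cl2, −78 °C) to give the 6α-triethylsilyl ether F2. Luche reduction (NaBH4, CeCl3·7H2O, MeOH, −78 °C) then delivers hydride axially on the β face, anti to the pseudoaxial 6α silyl ether, to give the 3α alcohol F3. Mitsunobu reaction with chloroacetic acid (PPh3, diisopropyl azodicarboxylate, toluene, 0 °C → rt) inverts C3 to the 3β chloroacetate F4. Thiourea and NaHCO3 in ethanol (50 °C) remove the chloroacetyl group without touching the benzoates to give the 3β alcohol F5, and HF·pyridine strips both silyl groups to give 18.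

3. Step 8. The sulfoxide may eliminate toward C7, or the allylic sulfenate may ionise with loss of benzoic acid and aromatisation. The fallback sets out from 10 and rejoins at 14, and it removes the C3 oxygen at the enol level. Silyloxy enone 10 with Tf2O and 2,6-di-tert-butyl-4-methylpyridine (CH2Cl2, 0 °C) should give, by γ-deprotonation at C6, the extended dienyl triflate F6 (C3(OTf)=C2 and C1=C6). Palladium-catalysed formate reduction (Pd(OAc)2, PPh3, n-Bu3N, HCO2H, DMF, 40 °C) then replaces the triflate by hydrogen to give diene 14; the vinyl triflate adds to zerovalent palladium much faster than the allylic benzoates ionise.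

Further compounds
F1 | step 9 | (5α-benzoyloxy-6α-hydroxy-3β,4β-isopropylidenedioxycyclohex-1-en-1-yl)methyl benzoate | O=C(OCC1=C[C@H]2OC(C)(C)O[C@H]2[C@H](OC(=O)c2ccccc2)[C@@H]1O)c1ccccc1
F2 | step 10 | [5α-benzoyloxy-4β-(tert-butyldimethylsilyloxy)-3-oxo-6α-(triethylsilyloxy)cyclohex-1-en-1-yl]methyl benzoate | O=C(OCC1=CC(=O)[C@@H](O[Si](C)(C)C(C)(C)C)[C@H](OC(=O)c2ccccc2)[C@@H]1O[Si](CC)(CC)CC)c1ccccc1
F3 | step 10 | [5α-benzoyloxy-4β-(tert-butyldimethylsilyloxy)-3α-hydroxy-6α-(triethylsilyloxy)cyclohex-1-en-1-yl]methyl benzoate | O=C(OCC1=C[C@H](O)[C@@H](O[Si](C)(C)C(C)(C)C)[C@H](OC(=O)c2ccccc2)[C@@H]1O[Si](CC)(CC)CC)c1ccccc1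
F4 | step 10 | [5α-benzoyloxy-4β-(tert-butyldimethylsilyloxy)-3β-(chloroacetoxy)-6α-(triethylsilyloxy)cyclohex-1-en-1-yl]methyl benzoate | O=C(OCC1=C[C@@H](OC(=O)CCl)[C@@H](O[Si](C)(C)C(C)(C)C)[C@H](OC(=O)c2ccccc2)[C@@H]1O[Si](CC)(CC)CC)c1ccccc1
F5 | step 10 | [5α-benzoyloxy-4β-(tert-butyldimethylsilyloxy)-3β-hydroxy-6α-(triethylsilyloxy)cyclohex-1-en-1-yl]methyl benzoate | O=C(OCC1=C[C@@H](O)[C@@H](O[Si](C)(C)C(C)(C)C)[C@H](OC(=O)c2ccccc2)[C@@H]1O[Si](CC)(CC)CC)c1ccccc1
F6 | step 8 | [5α-benzoyloxy-4β-(tert-butyldimethylsilyloxy)-3-(trifluoromethanesulfonyloxy)cyclohexa-1(6),2-dien-1-yl]methyl benzoate | O=C(OCC1=C[C@@H](OC(=O)c2ccccc2)[C@H](O[Si](C)(C)C(C)(C)C)C(OS(=O)(=O)C(F)(F)F)=C1)c1ccccc1
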